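The plan cuts the depside C(=O)–O bond together with the C1–C2 bond of ring A. Two features of ring A are exploited. The C4 and C6 oxygens and the C1 carboxyl carbon follow a polyketide pattern. That carboxyl carbon is also wedged between the C2 heptyl chain and the C6 oxygen, so the ester is forged while its acyl carbon is still an unhindered ketene terminus. The precursor is 3,5,7-trioxotetradecanoic acid masked as a diketo-dioxinone. On heating it sheds acetone, the C4 phenol of tert-butyl-protected ring B adds to the ketene, and a mild amine folds chain C2 onto the C7 ketone, aromatising ring A around the finished ester.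

Key step: step 6

Remark on the chemistry: the target has no stereocentre and no double-bond geometry, so the SMILES strings carry no stereodescriptors. All 1,3-dicarbonyl compounds are drawn as keto tautomers.

Step 1
Reactants: 1 2,2,6-trimethyl-4H-1,3-dioxin-4-one; 2 acetyl chloride
Product: 3 2,2-dimethyl-6-(2-oxopropyl)-4H-1,3-dioxin-4-one
Conditions: LiN(SiMe3)2 (2.1 equiv), 1 (2 equiv), THF, −78 °C; 2 (1 equiv), −78 → −20 °C; 1 M HCl
Reagents that add atoms: none
Why: Crossed Claisen-type γ-C-acylation of a vinylogous ester enolate, in which LiN(SiMe3)2 removes a proton from the C6 methyl group of 1, the acid chloride attacks the extended enolate at its γ-carbon, and the second equivalent of enolate takes up the acidic proton of 3 so that it is not acylated again.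

Step 2
Reactants: 3 2,2-dimethyl-6-(2-oxopropyl)-4H-1,3-dioxin-4-one; 4 octanoyl chloride
Product: 5 6-(2,4-dioxoundecyl)-2,2-dimethyl-4H-1,3-dioxin-4-one
Conditions: LiN(iPr)2 (4.2 equiv), 3 (2 equiv), THF, −78 → −40 °C; 4 (1 equiv), −78 °C; 1 M HCl to pH 3; surplus 3 recovered; 5 kept cold and used promptly
Reagents that add atoms: none
Why: Terminal-carbon Claisen acylation of a 1,3-dicarbonyl dianion, in which the base removes first a proton of the doubly activated CH2 and then one of the CH3 group of 3, only the last-formed and most basic carbanion attacks 4, and the surplus dianion neutralises the new 1,3-diketone and so prevents a second acylation.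

Step 3
Reactants: 6 2-methoxy-6-methylbenzoic acid; 7 1-iodobutane
Product: 8 2-methoxy-6-pentylbenzoic acid
Conditions: LiN(iPr)2 (2.3 equiv), THF, −78 → 0 °C; 7 (1.3 equiv), −78 °C → rt; 1 M HCl
Reagents that add atoms: none
Why: Lateral (benzylic) lithiation of an ortho-toluic acid followed by SN2 alkylation, in which the lithium carboxylate assists deprotonation of the C6 methyl group and shields its own carbonyl, and the benzylic carbanion displaces iodide from 7 to extend methyl to pentyl.

Step 4
Reactants: 8 2-methoxy-6-pentylbenzoic acid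
Product: 9 tert-butyl 2-methoxy-6-pentylbenzoate
Conditions: Cl3CC(=NH)OtBu (2.5 equiv), BF3·OEt2 (cat.), CH2Cl2–cyclohexane, rt
Reagents that add atoms: tert-butyl 2,2,2-trichloroacetimidate, CC(C)(C)OC(=N)C(Cl)(Cl)Cl
Why: Acid-catalysed O-tert-butylation with a trichloroacetimidate (SN1-type alkyl transfer), in which the new bond forms at the carboxyl oxygen and not at the carbonyl carbon, so the two ortho substituents that would block an ordinary esterification do not matter.

Step 5
Reactants: 9 tert-butyl 2-methoxy-6-pentylbenzoate
Product: 11 tert-butyl 4-hydroxy-2-methoxy-6-pentylbenzoate, via aryl pinacol boronate 10 (not isolated)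
Conditions: [Ir(OMe)(cod)]2 (1.5 mol %), 4,4′-di-tert-butyl-2,2′-bipyridine (3 mol %), B2pin2 (1 equiv), THF, 80 °C; evaporate; KHSO5 (as 2KHSO5·KHSO4·K2SO4), acetone–H2O, rt, 10 min; aq. NaHSO3
Reagents that add atoms: bis(pinacolato)diboron, CC1(C)OB(OC1(C)C)B1OC(C)(C)C(C)(C)O1 (boryl group of 10); potassium peroxymonosulfate, [K+].[O-]S(=O)(=O)OO (phenol oxygen of 11)
Why: Sterically governed iridium-catalysed aromatic C–H borylation followed in the same flask by oxidative 1,2-shift of the aryl group from boron to oxygen, selective because only C4–H among the three ring hydrogens has no ortho substituent, both positions next to the ester are occupied so that no directed borylation can intervene, and the hindered tert-butyl ester tolerates the short oxidation.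

Step 6
Reactants: 5 6-(2,4-dioxoundecyl)-2,2-dimethyl-4H-1,3-dioxin-4-one; 11 tert-butyl 4-hydroxy-2-methoxy-6-pentylbenzoate
Product: 14 tert-butyl 4-[(2-heptyl-4,6-dihydroxybenzoyl)oxy]-2-methoxy-6-pentylbenzoate, via acylketene 12 (not isolated), via aryl triketo ester 13 (not isolated)
Conditions: 11 (1 equiv, 0.5 M), 5 (1.4 equiv, in portions), toluene, 110 °C, Ar, until 5 is consumed (about 2 h); cool to rt; Et3N (3 equiv), 4 Å molecular sieves, rt, 16 h; 10% aq. citric acid
Reagents that add atoms: none
Why: Heating 5 triggers a retro-hetero-Diels–Alder loss of acetone to acylketene 12, and the phenol oxygen of 11 adds to its sp carbon, which at this stage has no ortho neighbours, to give aryl triketo ester 13 and with it the depside acyl C–O bond. The closest known chemistry is the diketo-dioxinone thermolysis, hydroxyl capture and aldol aromatisation sequence used for alkyl resorcylates, together with the routine acetoacetylation of phenols by simpler dioxinones. Once the mixture is cooled, Et3N deprotonates the usefully placed C2 methylene flanked by C1 and C3, and the enolate closes onto the C7 carbonyl (six-membered ring, 6-(enolendo)-exo-trig, ring A C1–C2 bond); dehydration of the aldol adduct and keto–enol shift at C3 and C5 then give the resorcinol ring, with C8–C14 ending up as the heptyl group next to the ester. No stereocentre survives, since the carbinol carbon of the aldol adduct becomes aromatic. The first selectivity needed is capture of 12 ahead of its unimolecular collapse to a 4-hydroxy-2-pyrone, a contest that depends only on phenol concentration and is therefore met by a concentrated solution of 11, portionwise addition of 5 and heating no longer than 5 needs to disappear. The second is aldol closure ahead of aryloxide loss from 13 (attack of the C5 enol oxygen or of C6 on C1, or E1cB reversal to 12), which is favoured because the C7 ketone is the more electrophilic carbonyl, the weak aprotic amine forms only a mono-enolate and brings no external nucleophile, and the CO2tBu group of ring B is twisted out of conjugation by its two ortho groups and so leaves the aryloxide a mediocre leaving group.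

Step 7
Reactants: 14 tert-butyl 4-[(2-heptyl-4,6-dihydroxybenzoyl)oxy]-2-methoxy-6-pentylbenzoate
Product: 15 tert-butyl 4-[(2-heptyl-4,6-dimethoxybenzoyl)oxy]-2-methoxy-6-pentylbenzoate
Conditions: MeI (8 equiv), K2CO3 (4 equiv), dry DMF, rt
Reagents that add atoms: iodomethane, CI
Why: Williamson ether synthesis (SN2 on MeI), in which both ring A phenols, including the hydrogen-bonded C6–OH, are alkylated alike by excess reagent, while the depside carbonyl is screened by its heptyl and oxygen ortho neighbours and the dry, alcohol-free medium supplies no nucleophile that could cleave it.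

Step 8
Reactants: 15 tert-butyl 4-[(2-heptyl-4,6-dimethoxybenzoyl)oxy]-2-methoxy-6-pentylbenzoate
Product: 16 4-[(2-heptyl-4,6-dimethoxybenzoyl)oxy]-2-methoxy-6-pentylbenzoic acid (CNP0274910.0)
Conditions: CF3CO2H–CH2Cl2 1:3, Et3SiH (3 equiv), 0 °C → rt
Reagents that add atoms: none
Why: AAL1 acidolysis of a tert-butyl ester, in which CF3CO2H ionises only the tertiary alkyl–oxygen bond, the aryl ester and the three methyl ethers have no such pathway, and Et3SiH reduces the tert-butyl cation to isobutane before it can alkylate the electron-rich C3 and C5 positions of ring A.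

Compound list
1 | 2,2,6-trimethyl-4H-1,3-dioxin-4-one | CC1=CC(=O)OC(C)(C)O1 | starting material
2 | acetyl chloride | CC(=O)Cl | starting material
3 | 2,2-dimethyl-6-(2-oxopropyl)-4H-1,3-dioxin-4-one | CC(=O)CC1=CC(=O)OC(C)(C)O1 | intermediate
4 | octanoyl chloride | CCCCCCCC(=O)Cl | starting material
5 | 6-(2,4-dioxoundecyl)-2,2-dimethyl-4H-1,3-dioxin-4-one | CCCCCCCC(=O)CC(=O)CC1=CC(=O)OC(C)(C)O1 | intermediate
6 | 2-methoxy-6-methylbenzoic acid | COc1cccc(C)c1C(=O)O | starting material
7 | 1-iodobutane | CCCCI | starting material
8 | 2-methoxy-6-pentylbenzoic acid | CCCCCc1cccc(OC)c1C(=O)O | intermediate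
9 | tert-butyl 2-methoxy-6-pentylbenzoate | CCCCCc1cccc(OC)c1C(=O)OC(C)(C)C | intermediate
10 | tert-butyl 2-methoxy-6-pentyl-4-(4,4,5,5-tetramethyl-1,3,2-dioxaborolan-2-yl)benzoate | CCCCCc1cc(B2OC(C)(C)C(C)(C)O2)cc(OC)c1C(=O)OC(C)(C)C | intermediate
11 | tert-butyl 4-hydroxy-2-methoxy-6-pentylbenzoate | CCCCCc1cc(O)cc(OC)c1C(=O)OC(C)(C)C | intermediate
12 | 3,5,7-trioxotetradec-1-en-1-one (acylketene) | CCCCCCCC(=O)CC(=O)CC(=O)C=C=O | intermediate
13 | tert-butyl 2-methoxy-6-pentyl-4-[(3,5,7-trioxotetradecanoyl)oxy]benzoate | CCCCCCCC(=O)CC(=O)CC(=O)CC(=O)Oc1cc(CCCCC)c(C(=O)OC(C)(C)C)c(OC)c1 | intermediate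
14 | tert-butyl 4-[(2-heptyl-4,6-dihydroxybenzoyl)oxy]-2-methoxy-6-pentylbenzoate | CCCCCCCc1cc(O)cc(O)c1C(=O)Oc1cc(CCCCC)c(C(=O)OC(C)(C)C)c(OC)c1 | intermediate
15 | tert-butyl 4-[(2-heptyl-4,6-dimethoxybenzoyl)oxy]-2-methoxy-6-pentylbenzoate | CCCCCCCc1cc(OC)cc(OC)c1C(=O)Oc1cc(CCCCC)c(C(=O)OC(C)(C)C)c(OC)c1 | intermediate
16 | 4-[(2-heptyl-4,6-dimethoxybenzoyl)oxy]-2-methoxy-6-pentylbenzoic acid | CCCCCCCc1cc(OC)cc(OC)c1C(=O)Oc1cc(CCCCC)c(C(=O)O)c(OC)c1 | target

Total step count: 8. Longest linear sequence: 6 steps (steps 3 to 8, from 6). The dioxinone branch (steps 1 and 2) joins at step 6.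

Steps most likely to fail

**Step 6.**
- What may go wrong: internal lactonisation of the ketene may outrun capture by the phenol. Heat- or base-induced departure of the ring B aryloxide from the open-chain ester may also outrun aldol closure, so that material drains away as pyrone.
- Fallback: it sets out from 5 and 11 and comes back at 15. Ring A is built on a disposable alcohol and the depside bond is made afterwards.
- Thermolysis of 5 in toluene with benzyl alcohol should give, through 12, benzyl 3,5,7-trioxotetradecanoate F1, which Et3N aromatises to benzyl 2-heptyl-4,6-dihydroxybenzoate F2.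
- MeI and K2CO3 then give benzyl 2-heptyl-4,6-dimethoxybenzoate F3.
- Hydrogenolysis (H2, Pd/C, EtOAc), which is indifferent to crowding at the carbonyl, gives 2-heptyl-4,6-dimethoxybenzoic acid F4.
- (COCl)2 with catalytic DMF gives 2-heptyl-4,6-dimethoxybenzoyl chloride F5. This small, strongly electrophilic acyl donor is joined to 11 with Et3N and DMAP in CH2Cl2 to give 15.

**Step 2.**
- What may go wrong: proton transfer from product to dianion, O-acylation or double acylation can erode the conversion. So can premature aromatisation of the sensitive product during work-up or on silica.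
- Fallback: it sets out from 1 and 4 and comes back at 5. Hard-enolate chemistry is replaced by soft enolisation on a removable activating ester.
- The lithium enolate of 1 is acylated with allyl 3-chloro-3-oxopropanoate to give allyl 4-(2,2-dimethyl-4-oxo-4H-1,3-dioxin-6-yl)-3-oxobutanoate F6.
- MgCl2, pyridine and 4 in CH2Cl2 C-acylate its malonate-like CH2 to give allyl 2-[(2,2-dimethyl-4-oxo-4H-1,3-dioxin-6-yl)acetyl]-3-oxodecanoate F7. Its methine is enolised and has no defined configuration.
- Tsuji–Trost deallylation with Pd(PPh3)4 and morpholine, with spontaneous loss of CO2, then delivers 5 under nearly neutral conditions.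

**Step 7.**
- What may go wrong: slow alkylation of the hydrogen-bonded C6–OH may leave phenoxide in contact with the aryl ester long enough for acyl transfer or expulsion of the ring B aryloxide.
- Fallback: it sets out from 14 and comes back at 15. The one-pot anionic alkylation is replaced by a staged sequence without carbonate base.
- A Mitsunobu reaction (MeOH, PPh3, DIAD, THF) etherifies the free C4–OH to give tert-butyl 4-[(2-heptyl-6-hydroxy-4-methoxybenzoyl)oxy]-2-methoxy-6-pentylbenzoate F8.
- Purdie methylation (MeI, Ag2O, CH2Cl2, dark) then alkylates the chelated C6–OH with silver-assisted departure of iodide to give 15.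

Further compounds
F1 | step 6 | benzyl 3,5,7-trioxotetradecanoate | CCCCCCCC(=O)CC(=O)CC(=O)CC(=O)OCc1ccccc1
F2 | step 6 | benzyl 2-heptyl-4,6-dihydroxybenzoate | CCCCCCCc1cc(O)cc(O)c1C(=O)OCc1ccccc1
F3 | step 6 | benzyl 2-heptyl-4,6-dimethoxybenzoate | CCCCCCCc1cc(OC)cc(OC)c1C(=O)OCc1ccccc1
F4 | step 6 | 2-heptyl-4,6-dimethoxybenzoic acid | CCCCCCCc1cc(OC)cc(OC)c1C(=O)O
F5 | step 6 | 2-heptyl-4,6-dimethoxybenzoyl chloride | CCCCCCCc1cc(OC)cc(OC)c1C(=O)Cl
F6 | step 2 | allyl 4-(2,2-dimethyl-4-oxo-4H-1,3-dioxin-6-yl)-3-oxobutanoate | C=CCOC(=O)CC(=O)CC1=CC(=O)OC(C)(C)O1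
F7 | step 2 | allyl 2-[(2,2-dimethyl-4-oxo-4H-1,3-dioxin-6-yl)acetyl]-3-oxodecanoate | CCCCCCCC(=O)C(C(=O)OCC=C)C(=O)CC1=CC(=O)OC(C)(C)O1
F8 | step 7 | tert-butyl 4-[(2-heptyl-6-hydroxy-4-methoxybenzoyl)oxy]-2-methoxy-6-pentylbenzoate | CCCCCCCc1cc(OC)cc(O)c1C(=O)Oc1cc(CCCCC)c(C(=O)OC(C)(C)C)c(OC)c1
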